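I start from the green run.

- green: D 0.80 M; J 88 mM (held); L 0.7 mol%; run made earlier
- flask: D 0.80 M; J 88 mM (held); L 1.4 mol%; time 20 h

green run (percent of the D charged): time / h: G / % = 0.333: 4.0; 0.500: 4.4; 0.667: 3.6; 1.00: 7.3; 1.50: 10.7; 2.50: 14.3; 4.00: 19.3

(standard deviation of a reading: 1 percentage point)

- at the start none of Q is dissolved
- steps thought possible: J <-> Q; D + Q + L -> L + G; L + G -> E; Q + G -> X
- no earlier run changes the charge of L; that part of a forecast is a guess

- the G standing at 20 h, as a percentage of the D charged
- the change that raises the amount of G at 20 h, in percent of the D charged most ("none" if none brings more than 2 percentage points) (Saturday's / Monday's / Tuesday's / none)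
- amount of G at 20 h, in percent of the D charged, after Tuesday's

- Saturday's: doubling the saturation concentration of J, all else as stated
- Monday's: doubling the transfer coefficient of J, all else as stated
- Tuesday's: doubling the amount of L, all else as stated

I read the green table downward. Its earliest rows, 4.0 %, 4.4 % and 3.6 %, do not climb beyond a scatter of 1 percentage point, so I take no rate from them. The row at 1.50 h, with 10.7 %, is the one I read as still straight, and following one molecule of D it gives a chance per hour of being taken of 0.0754 h⁻¹ in the green run. The next row tests this: the line gives 17.2 % at 2.50 h, against 14.3 % read. The last row is sharper, with 26.0 % against 19.3 %, so by 4.00 h the green run falls short by 6.8 points, more than the scatter. For the flask, with twice the L of the green run, I guess that the chance doubles too. My taking chance is then 0.151 h⁻¹, the fraction of the remaining D taken per hour, a pseudo-first-order constant. Unfaded, it gives 95.1 % of the D taken by 20 h. I hold that as an upper line for G, and the rows do not tell me how far below it G stands.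

The forecast puts G in the flask at 28 %, within 12 % to 36 %, and names Tuesday's as the best change, giving 37 %, within 12 % to 48 %. Its ground: “I favour catalyst death, where G plateaus”.

The flask gives 35.8 % of G, and Tuesday's is the best change, adding 3.8 points to reach 39.6 %.

    J ⇌ Q, rate k1*(csat - [Q]) (kL = 1.00 min⁻¹)
    D + Q + L → L + G (k = 2.30 M⁻² min⁻¹)
    L + G → E (k = 0.00590 M⁻¹ min⁻¹)
    Q + G → X (k = 0.00880 M⁻¹ min⁻¹)

In the flask the taking chance gives 26.1 % of the D taken at 2.00 h, against 22.8 % found, but at 20 h D stands at 28.4 % where the chance leaves 4.88 %, with L down to 12.0 % of its charge. At 20 h G in the flask is made at 0.276 of the rate at which it is used, and at 4.66 h the path to X uses G 16 times as fast as the path to E.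

For a neighbouring flask, the same charge read at 12 h, the taking chance gives 83.7 % of the D taken. Computed, 65.0 % is taken, with G at 44.4 % and X at 19.6 %.

The earlier runs and the new flask come from a simulation with made-up constants.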